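Retrosynthesis: cut first the side-chain bond between C2' and C3' of the diene (alkene–alkyne coupling on a propynyl group), then the acetate, the enone (back to a β,γ-epoxy ketone), the lactone carbonyl (back to a 1,4-diol) and the ring epoxide; the central cut is the bond between the spiro carbon C5 and the ring CH2 C10, followed by the cyclopentene C=C, the oxirane, two allyl–carbinol bonds and the trisubstituted C=C.
Forward: the chain is joined by olefination and double allylation (steps 1–4), the oxirane is made (5), the five-membered carbocycle is closed by metathesis (6) and expanded to the six-membered ring (7); ring epoxide (8), γ-lactone (10), enone and acetate (11, 12) and the diene side chain (13) follow.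
Enabling feature: the spiro carbon C5 sits between the ring ketone C6 and the lactone carbinol carbon C1, a ketone–quaternary carbon–carbinol triad that is what a 1,2-shift of a ring carbon onto the nearer carbon of a 2,3-epoxy tertiary alcohol leaves behind, so a symmetric cyclopent-3-enol can grow into the cyclohexenone ring.
Stereochemistry: the Shi epoxidation sets the (2R,3R)-oxirane; the rearrangement turns it into C5 (inversion) and C1 (retention); the C1 hydroxyl then steers the ring epoxidation that becomes C9; the alkene geometries come from the Still–Gennari olefination (Z) and from syn addition in the last coupling (E,E).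
The two-carbon arm of the lactone is carried as a silyl-protected 2-hydroxyethyl group, and the cyclopentene is closed only after the asymmetric epoxidation, so that at each oxidation the intended alkene is the only reactive one.

Key step: step 7

Remark: compounds 1, 2, 4, 7, 20 and the ketone catalyst of step 5 are taken as purchased; aldehyde 5 is volatile and is carried on as a dried solution.

Step 1
Reactants: 1 methyl 2-[bis(2,2,2-trifluoroethoxy)phosphoryl]acetate; 2 tert-butyl(2-iodoethoxy)dimethylsilane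
Product: 3 methyl 2-[bis(2,2,2-trifluoroethoxy)phosphoryl]-4-[(tert-butyldimethylsilyl)oxy]butanoate (racemic)
Conditions: NaH, DMF, 0 °C to rt
Reagents that add atoms: none
Why: SN2 C-alkylation of the stabilised phosphonoacetate anion with a primary iodide, the usual entry to α-substituted Still–Gennari reagents, with a slight excess of 1 to hold back dialkylation.

Step 2
Reactants: 4 but-2-yn-1-ol
Product: 5 but-2-ynal
Conditions: MnO2, CH2Cl2, rt
Reagents that add atoms: none
Why: MnO2 oxidation of a propargylic alcohol stops at the aldehyde and leaves the alkyne alone.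

Step 3
Reactants: 3 methyl 2-[bis(2,2,2-trifluoroethoxy)phosphoryl]-4-[(tert-butyldimethylsilyl)oxy]butanoate; 5 but-2-ynal
Product: 6 methyl (2Z)-2-{2-[(tert-butyldimethylsilyl)oxy]ethyl}hex-2-en-4-ynoate
Conditions: KN(SiMe3)2, 18-crown-6, THF, −78 °C
Reagents that add atoms: none
Why: Still–Gennari variant of the Horner–Wadsworth–Emmons olefination, in which the electron-poor phosphonate eliminates from the kinetic adduct and so should place the ester cis to the propynyl group (Z alkene).

Step 4
Reactants: 6 methyl (2Z)-2-{2-[(tert-butyldimethylsilyl)oxy]ethyl}hex-2-en-4-ynoate; 7 allylmagnesium bromide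
Product: 9 (5Z)-5-{2-[(tert-butyldimethylsilyl)oxy]ethyl}-4-(prop-2-en-1-yl)nona-1,5-dien-7-yn-4-ol, via allyl ketone 8 (not isolated)
Conditions: allylmagnesium bromide (2.5 equiv), Et2O, −78 to 0 °C; aq NH4Cl
Reagents that add atoms: allylmagnesium bromide (second equivalent), C=CC[Mg]Br
Why: double 1,2-addition of an allyl Grignard reagent to an ester, in which the first equivalent gives the allyl ketone with loss of methoxide and the second adds to that more reactive ketone (allyl reagents add at carbonyl carbon in preference to conjugate positions), which should leave the alkene geometry untouched.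

Step 5
Reactants: 9 (5Z)-5-{2-[(tert-butyldimethylsilyl)oxy]ethyl}-4-(prop-2-en-1-yl)nona-1,5-dien-7-yn-4-ol
Product: 10 4-[(2R,3R)-2-{2-[(tert-butyldimethylsilyl)oxy]ethyl}-3-(prop-1-yn-1-yl)oxiran-2-yl]hepta-1,6-dien-4-ol
Conditions: 1,2:4,5-di-O-isopropylidene-β-D-erythro-2,3-hexodiulo-2,6-pyranose (D-fructose-derived Shi ketone, 0.3 equiv), Oxone (2KHSO5·KHSO4·K2SO4), K2CO3, Bu4NHSO4, MeCN/CH2(OMe)2, aq Na2B4O7 buffer, 0 °C
Reagents that add atoms: potassium peroxymonosulfate (active component of Oxone), [K+].[O-]S(=O)(=O)OO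
Why: Shi asymmetric epoxidation, in which the electrophilic chiral dioxirane should take the trisubstituted enyne alkene ahead of the two monosubstituted allyl alkenes and the alkyne, and in which the spiro transition state with the vinylic hydrogen in the hindered quadrant should deliver oxygen to the face that makes both oxirane carbons R, the Z geometry keeping propynyl cis to the carbinol carbon.

Step 6
Reactants: 10 4-[(2R,3R)-2-{2-[(tert-butyldimethylsilyl)oxy]ethyl}-3-(prop-1-yn-1-yl)oxiran-2-yl]hepta-1,6-dien-4-ol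
Product: 11 1-[(2R,3R)-2-{2-[(tert-butyldimethylsilyl)oxy]ethyl}-3-(prop-1-yn-1-yl)oxiran-2-yl]cyclopent-3-en-1-ol
Conditions: first-generation Grubbs catalyst RuCl2(PCy3)2(=CHPh) (5 mol %), CH2Cl2, 40 °C
Reagents that add atoms: none
Why: ring-closing metathesis of a 4,4-disubstituted 1,6-diene to a cyclopentene with loss of ethylene, a fast closure that this phosphine catalyst should achieve without engaging the internal alkyne, the oxirane or the free hydroxyl, and without touching a stereocentre.

Step 7
Reactants: 11 1-[(2R,3R)-2-{2-[(tert-butyldimethylsilyl)oxy]ethyl}-3-(prop-1-yn-1-yl)oxiran-2-yl]cyclopent-3-en-1-ol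
Product: 12 (6R)-6-{2-[(tert-butyldimethylsilyl)oxy]ethyl}-6-[(1R)-1-hydroxybut-2-yn-1-yl]cyclohex-3-en-1-one
Conditions: BF3·OEt2 (0.5 equiv), CH2Cl2, −78 °C; aq NaHCO3
Reagents that add atoms: none
Why: BF3 binds the oxirane oxygen, the C–O bond at the fully substituted carbon lengthens, and a ring CH2 of the cyclopentenol lying antiperiplanar to it shifts from the carbinol carbon, whose oxygen becomes the ketone. The closest known reaction type is the Lewis acid semipinacol rearrangement of 2,3-epoxy tertiary alcohols to β-hydroxy ketones with an α-quaternary carbon, including ring expansions of cycloalkanols. The six-membered ring arises by ring expansion through a 1,2-alkyl shift (five to six), not by a cyclisation, so no exo or endo mode applies. The quaternary carbon forms with inversion at the oxirane carbon and the carbinol carbon keeps its C–O bond, so both new descriptors (6R and 1R) are dictated by the (2R,3R)-oxirane of step 5. The step needs cleavage at the fully substituted carbon next to the carbinol and not at the propargylic CH, which the higher substitution of that carbon, the anchimeric push of the migrating bond from the adjacent carbinol and the inductive pull of the sp carbon on the other oxirane carbon should secure, while the two ring CH2 groups are equivalent and lead to the same ketone. Low temperature and a basic quench should keep the double bond β,γ to the ketone and the silyl ether in place.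

Step 8
Reactants: 12 (6R)-6-{2-[(tert-butyldimethylsilyl)oxy]ethyl}-6-[(1R)-1-hydroxybut-2-yn-1-yl]cyclohex-3-en-1-one
Product: 13 (1R,4S,6S)-4-{2-[(tert-butyldimethylsilyl)oxy]ethyl}-4-[(1R)-1-hydroxybut-2-yn-1-yl]-7-oxabicyclo[4.1.0]heptan-3-one
Conditions: VO(acac)2 (5 mol %), t-BuOOH, CH2Cl2, 0 °C to rt
Reagents that add atoms: tert-butyl hydroperoxide, CC(C)(C)OO
Why: hydroxyl-directed epoxidation, in which the vanadate ester of the secondary alcohol (bishomoallylic to the only alkene) should deliver the peroxide oxygen to the ring face cis to the carbinol branch and so set both oxirane carbons (1R,6S), the alkyne and ketone being inert and the syn placement of hydroxyl and oxirane ruling out backside opening to a tetrahydrofuran.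

Step 9
Reactants: 13 (1R,4S,6S)-4-{2-[(tert-butyldimethylsilyl)oxy]ethyl}-4-[(1R)-1-hydroxybut-2-yn-1-yl]-7-oxabicyclo[4.1.0]heptan-3-one
Product: 14 (1R,4S,6S)-4-(2-hydroxyethyl)-4-[(1R)-1-hydroxybut-2-yn-1-yl]-7-oxabicyclo[4.1.0]heptan-3-one
Conditions: HF·pyridine, pyridine, THF, 0 °C
Reagents that add atoms: none
Why: fluoride cleavage of a primary silyl ether under buffered conditions that should spare the β,γ-epoxy ketone and avoid retro-aldol cleavage of the β-hydroxy ketone.

Step 10
Reactants: 14 (1R,4S,6S)-4-(2-hydroxyethyl)-4-[(1R)-1-hydroxybut-2-yn-1-yl]-7-oxabicyclo[4.1.0]heptan-3-one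
Product: 17 (1S,2'R,3R,6R)-2'-(prop-1-yn-1-yl)spiro[7-oxabicyclo[4.1.0]heptane-3,3'-oxolane]-4,5'-dione, via hydroxy aldehyde 15 (not isolated), via lactol 16 (not isolated)
Conditions: TEMPO (0.2 equiv), PhI(OAc)2 (2.5 equiv), CH2Cl2, rt
Reagents that add atoms: none
Why: oxoammonium-mediated oxidative lactonisation of a 1,4-diol, in which the primary alcohol is oxidised first, the aldehyde is trapped by the secondary hydroxyl as a five-membered lactol and this is oxidised on to the γ-lactone without touching a stereocentre.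

Step 11
Reactants: 17 (1S,2'R,3R,6R)-2'-(prop-1-yn-1-yl)spiro[7-oxabicyclo[4.1.0]heptane-3,3'-oxolane]-4,5'-dione
Product: 18 (1R,5R,9S)-9-hydroxy-1-(prop-1-yn-1-yl)-2-oxaspiro[4.5]dec-7-ene-3,6-dione
Conditions: DBU (0.2 equiv), CH2Cl2, 0 °C
Reagents that add atoms: none
Why: base-catalysed E1cB opening of a β,γ-epoxy ketone, in which enolisation at the only α-CH2 expels the oxirane oxygen to give the γ-hydroxy enone while the C–O bond at C9 stays intact (9S), retro-aldol being excluded now that the carbinol oxygen is acylated.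

Step 12
Reactants: 18 (1R,5R,9S)-9-hydroxy-1-(prop-1-yn-1-yl)-2-oxaspiro[4.5]dec-7-ene-3,6-dione
Product: 19 (1R,5R,9S)-3,6-dioxo-1-(prop-1-yn-1-yl)-2-oxaspiro[4.5]dec-7-en-9-yl acetate
Conditions: Ac2O, pyridine, DMAP (cat.), CH2Cl2, 0 °C
Reagents that add atoms: acetic anhydride, CC(=O)OC(C)=O
Why: DMAP-catalysed O-acetylation of the secondary allylic alcohol with retention, which also removes a free allylic alcohol before the ruthenium step.

Step 13
Reactants: 19 (1R,5R,9S)-3,6-dioxo-1-(prop-1-yn-1-yl)-2-oxaspiro[4.5]dec-7-en-9-yl acetate; 20 2-methylpent-4-en-2-ol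
Product: 21 (+)-miliusane XVII, (1R,5R,9S)-1-[(1E,4E)-6-hydroxy-2,6-dimethylhepta-1,4-dien-1-yl]-3,6-dioxo-2-oxaspiro[4.5]dec-7-en-9-yl acetate
Conditions: [CpRu(MeCN)3]PF6 (10 mol %), acetone, rt
Reagents that add atoms: none
Why: ruthenium-catalysed alkene–alkyne coupling (formal Alder-ene reaction) through a ruthenacyclopentene, in which the new C–C bond should form at the less hindered methyl-bearing alkyne carbon, hydrogen is delivered cis to it (1E) and β-hydride elimination from the allylic CH2 gives the 4E alkene of the 1,4-diene, no stereocentre being touched.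

Compound list
1 | methyl 2-[bis(2,2,2-trifluoroethoxy)phosphoryl]acetate | COC(=O)CP(=O)(OCC(F)(F)F)OCC(F)(F)F | starting material
2 | tert-butyl(2-iodoethoxy)dimethylsilane | CC(C)(C)[Si](C)(C)OCCI | starting material
3 | methyl 2-[bis(2,2,2-trifluoroethoxy)phosphoryl]-4-[(tert-butyldimethylsilyl)oxy]butanoate (racemic) | COC(=O)C(CCO[Si](C)(C)C(C)(C)C)P(=O)(OCC(F)(F)F)OCC(F)(F)F | intermediate
4 | but-2-yn-1-ol | CC#CCO | starting material
5 | but-2-ynal | CC#CC=O | intermediate
6 | methyl (2Z)-2-{2-[(tert-butyldimethylsilyl)oxy]ethyl}hex-2-en-4-ynoate | CC#C/C=C(/CCO[Si](C)(C)C(C)(C)C)C(=O)OC | intermediate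
7 | allylmagnesium bromide | C=CC[Mg]Br | starting material
8 | (5Z)-5-{2-[(tert-butyldimethylsilyl)oxy]ethyl}nona-1,5-dien-7-yn-4-one | C=CCC(=O)/C(CCO[Si](C)(C)C(C)(C)C)=C\C#CC | intermediate
9 | (5Z)-5-{2-[(tert-butyldimethylsilyl)oxy]ethyl}-4-(prop-2-en-1-yl)nona-1,5-dien-7-yn-4-ol | C=CCC(O)(CC=C)/C(CCO[Si](C)(C)C(C)(C)C)=C\C#CC | intermediate
10 | 4-[(2R,3R)-2-{2-[(tert-butyldimethylsilyl)oxy]ethyl}-3-(prop-1-yn-1-yl)oxiran-2-yl]hepta-1,6-dien-4-ol | C=CCC(O)(CC=C)[C@]1(CCO[Si](C)(C)C(C)(C)C)O[C@@H]1C#CC | intermediate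
11 | 1-[(2R,3R)-2-{2-[(tert-butyldimethylsilyl)oxy]ethyl}-3-(prop-1-yn-1-yl)oxiran-2-yl]cyclopent-3-en-1-ol | OC1(CC=CC1)[C@]2(CCO[Si](C)(C)C(C)(C)C)O[C@@H]2C#CC | intermediate
12 | (6R)-6-{2-[(tert-butyldimethylsilyl)oxy]ethyl}-6-[(1R)-1-hydroxybut-2-yn-1-yl]cyclohex-3-en-1-one | O=C1CC=CC[C@@]1(CCO[Si](C)(C)C(C)(C)C)[C@H](O)C#CC | intermediate
13 | (1R,4S,6S)-4-{2-[(tert-butyldimethylsilyl)oxy]ethyl}-4-[(1R)-1-hydroxybut-2-yn-1-yl]-7-oxabicyclo[4.1.0]heptan-3-one | O=C1C[C@H]2O[C@H]2C[C@@]1(CCO[Si](C)(C)C(C)(C)C)[C@H](O)C#CC | intermediate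
14 | (1R,4S,6S)-4-(2-hydroxyethyl)-4-[(1R)-1-hydroxybut-2-yn-1-yl]-7-oxabicyclo[4.1.0]heptan-3-one | O=C1C[C@H]2O[C@H]2C[C@@]1(CCO)[C@H](O)C#CC | intermediate
15 | 2-{(1S,3R,6R)-3-[(1R)-1-hydroxybut-2-yn-1-yl]-4-oxo-7-oxabicyclo[4.1.0]heptan-3-yl}acetaldehyde | O=C1C[C@H]2O[C@H]2C[C@@]1(CC=O)[C@H](O)C#CC | intermediate
16 | (1S,2'R,3R,6R)-5'-hydroxy-2'-(prop-1-yn-1-yl)spiro[7-oxabicyclo[4.1.0]heptane-3,3'-oxolan]-4-one (both anomers) | O=C1C[C@H]2O[C@H]2C[C@]13CC(O)O[C@@H]3C#CC | intermediate
17 | (1S,2'R,3R,6R)-2'-(prop-1-yn-1-yl)spiro[7-oxabicyclo[4.1.0]heptane-3,3'-oxolane]-4,5'-dione | O=C1C[C@H]2O[C@H]2C[C@]13CC(=O)O[C@@H]3C#CC | intermediate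
18 | (1R,5R,9S)-9-hydroxy-1-(prop-1-yn-1-yl)-2-oxaspiro[4.5]dec-7-ene-3,6-dione | O[C@@H]1C=CC(=O)[C@@]2(CC(=O)O[C@@H]2C#CC)C1 | intermediate
19 | (1R,5R,9S)-3,6-dioxo-1-(prop-1-yn-1-yl)-2-oxaspiro[4.5]dec-7-en-9-yl acetate | CC(=O)O[C@@H]1C=CC(=O)[C@@]2(CC(=O)O[C@@H]2C#CC)C1 | intermediate
20 | 2-methylpent-4-en-2-ol | CC(C)(O)CC=C | starting material
21 | (+)-miliusane XVII, (1R,5R,9S)-1-[(1E,4E)-6-hydroxy-2,6-dimethylhepta-1,4-dien-1-yl]-3,6-dioxo-2-oxaspiro[4.5]dec-7-en-9-yl acetate | CC(=O)O[C@@H]1C=CC(=O)[C@@]2(CC(=O)O[C@@H]2/C=C(\C)C/C=C/C(C)(C)O)C1 | target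

Total step count: 13. Longest linear sequence: 12 steps (steps 1 and 3 to 13); step 2 is the only step off this line.

Steps most likely to fail

Step 5. The epoxidation may lack discrimination: the enyne alkene is crowded by the neighbouring quaternary carbinol and deactivated by its allylic oxygen, so oxidation of the allyl groups or a loss of face selectivity could intervene. The fallback sets out from ester 6, replaces reagent control by hydroxyl-bound titanium delivery, and returns at 10. Reduction of 6 with i-Bu2AlH (CH2Cl2, −78 °C) should give (2Z)-2-{2-[(tert-butyldimethylsilyl)oxy]ethyl}hex-2-en-4-yn-1-ol F1. Sharpless asymmetric epoxidation (Ti(OiPr)4, L-(+)-diethyl tartrate, t-BuOOH, 4 Å sieves, CH2Cl2, −20 °C) should oxidise the only alkene, which is allylic to the hydroxyl, and give [(2S,3R)-2-{2-[(tert-butyldimethylsilyl)oxy]ethyl}-3-(prop-1-yn-1-yl)oxiran-2-yl]methanol F2, the same spatial arrangement as in 10. Oxidation with TEMPO, catalytic NaOCl and NaClO2 should give (2R,3R)-2-{2-[(tert-butyldimethylsilyl)oxy]ethyl}-3-(prop-1-yn-1-yl)oxirane-2-carboxylic acid F3, and Me3SiCHN2 should convert it to methyl (2R,3R)-2-{2-[(tert-butyldimethylsilyl)oxy]ethyl}-3-(prop-1-yn-1-yl)oxirane-2-carboxylate F4. Double addition of allylmagnesium bromide (two equivalents) at −78 °C should then give 10.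

Step 7. The rearrangement may be overtaken by oxirane opening without migration (capture of the developing cation by fluoride or by the neighbouring hydroxyl), by cleavage at the propargylic carbon, or by acid-promoted drift of the ring double bond into conjugation. The fallback sets out from 10 and returns at 12 with rearrangement and ring formation interchanged. BF3·OEt2 on the open-chain diallyl carbinol 10 should shift one freely rotating allyl group in the same semipinacol sense to give (5R,6R)-5-{2-[(tert-butyldimethylsilyl)oxy]ethyl}-6-hydroxy-5-(prop-2-en-1-yl)non-1-en-7-yn-4-one F5. Ring-closing metathesis of its two allyl groups with the first-generation Grubbs catalyst RuCl2(PCy3)2(=CHPh) should then close the cyclohexenone 12.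

Step 8. The directed epoxidation may show poor facial selectivity, because a bishomoallylic hydroxyl steers only weakly and the carbinol branch must turn axial to reach the alkene. The fallback sets out from 12, uses steric control followed by inversion, and returns at 19. HF·pyridine should give (6R)-6-(2-hydroxyethyl)-6-[(1R)-1-hydroxybut-2-yn-1-yl]cyclohex-3-en-1-one F6. TEMPO/PhI(OAc)2 should lactonise it to (1R,5R)-1-(prop-1-yn-1-yl)-2-oxaspiro[4.5]dec-8-ene-3,6-dione F7. m-CPBA (NaHCO3, CH2Cl2) should then attack the face of the lactone CH2, away from the propynyl-bearing carbon, to give (1R,2'R,3R,6S)-2'-(prop-1-yn-1-yl)spiro[7-oxabicyclo[4.1.0]heptane-3,3'-oxolane]-4,5'-dione F8. DBU should open it to (1R,5R,9R)-9-hydroxy-1-(prop-1-yn-1-yl)-2-oxaspiro[4.5]dec-7-ene-3,6-dione F9, the C9 epimer of 18. A Mitsunobu reaction with PPh3, diisopropyl azodicarboxylate and acetic acid should invert C9 and give acetate 19 directly.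

Further compounds
F1 | step 5 | (2Z)-2-{2-[(tert-butyldimethylsilyl)oxy]ethyl}hex-2-en-4-yn-1-ol | CC#C/C=C(/CCO[Si](C)(C)C(C)(C)C)CO
F2 | step 5 | [(2S,3R)-2-{2-[(tert-butyldimethylsilyl)oxy]ethyl}-3-(prop-1-yn-1-yl)oxiran-2-yl]methanol | OC[C@]1(CCO[Si](C)(C)C(C)(C)C)O[C@@H]1C#CC
F3 | step 5 | (2R,3R)-2-{2-[(tert-butyldimethylsilyl)oxy]ethyl}-3-(prop-1-yn-1-yl)oxirane-2-carboxylic acid | OC(=O)[C@]1(CCO[Si](C)(C)C(C)(C)C)O[C@@H]1C#CC
F4 | step 5 | methyl (2R,3R)-2-{2-[(tert-butyldimethylsilyl)oxy]ethyl}-3-(prop-1-yn-1-yl)oxirane-2-carboxylate | COC(=O)[C@]1(CCO[Si](C)(C)C(C)(C)C)O[C@@H]1C#CC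
F5 | step 7 | (5R,6R)-5-{2-[(tert-butyldimethylsilyl)oxy]ethyl}-6-hydroxy-5-(prop-2-en-1-yl)non-1-en-7-yn-4-one | C=CCC(=O)[C@](CC=C)(CCO[Si](C)(C)C(C)(C)C)[C@H](O)C#CC
F6 | step 8 | (6R)-6-(2-hydroxyethyl)-6-[(1R)-1-hydroxybut-2-yn-1-yl]cyclohex-3-en-1-one | O=C1CC=CC[C@@]1(CCO)[C@H](O)C#CC
F7 | step 8 | (1R,5R)-1-(prop-1-yn-1-yl)-2-oxaspiro[4.5]dec-8-ene-3,6-dione | O=C1CC=CC[C@]12CC(=O)O[C@@H]2C#CC
F8 | step 8 | (1R,2'R,3R,6S)-2'-(prop-1-yn-1-yl)spiro[7-oxabicyclo[4.1.0]heptane-3,3'-oxolane]-4,5'-dione | O=C1C[C@@H]2O[C@@H]2C[C@]13CC(=O)O[C@@H]3C#CC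
F9 | step 8 | (1R,5R,9R)-9-hydroxy-1-(prop-1-yn-1-yl)-2-oxaspiro[4.5]dec-7-ene-3,6-dione | O[C@H]1C=CC(=O)[C@@]2(CC(=O)O[C@@H]2C#CC)C1
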